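| setting | larch | cedar | ash |
|---|---|---|---|
| substrate | 250 mM | 250 mM | 250 mM |
| partner | 200 mM | 200 mM | 500 mM |
| product |  | 75.0 mM |  |
| time |  |  | 15 h |

| run | time / h | [product] / mM |
|---|---|---|
| larch run | 2.1 | 87.2 |
| larch run | 4.3 | 97.8 |
| larch run | 6.4 | 103.0 |
| larch run | 8.6 | 102.6 |
| larch run | 11 | 104.7 |
| larch run | 13 | 106.9 |
| larch run | 15 | 108.1 |
| cedar run | 2.1 | 163.8 |
| cedar run | 4.3 | 173.2 |
| cedar run | 6.4 | 179.1 |
| cedar run | 8.6 | 178.9 |
| cedar run | 11 | 180.7 |
| cedar run | 13 | 180.5 |
| cedar run | 15 | 180.3 |

(scatter of a reading: 1 mM)

1. product in the ash run at 15 h, as a share of the substrate charged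

- Overall: substrate + partner -> product.
- Constant volume, constant temperature.
- "The second partner" is partner.

- At late times the larch run read 108.1 mM at 15 h, and I turned the question round: for the larch run to have gone to its end by the overall equation, c(product) would have had to reach the 200 mM of partner charged, the limiting reagent there by that equation.
- I froze the stall share, the product made by 15 h over the charge of the limiting reagent, which read 54.0 % in the larch run, so that flask stood 91.9 mM short of its limit.
- The cedar run held 75.0 mM of product from the start and still read a stall share of 52.7 %, close to the larch reading.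
- In the ash run substrate was the limiting reagent by the overall equation, with 250 mM against 500 mM of partner, so holding the share frozen gave me 135 mM, which is 54.0 % of the substrate charged.
- The forecast stood higher at 75 %, shaded down from 79 %, and it read the stall thus: “something is dying, most likely a catalyst or active species, or the partner is being lost to a side path”.
- The ash run gave 65.6 %, so its stall share stood above the 54.0 % of the larch run and the 52.7 % of the cedar run.

    substrate + partner → product (4.032 L mol⁻¹ h⁻¹)
    2 substrate → homo dimer (3.006 L mol⁻¹ h⁻¹)
    2 partner → lost reagent (1.127 L mol⁻¹ h⁻¹)

- At the start of the larch run, substrate fell to homo dimer at 376 mM h⁻¹, faster than product formed at 202 mM h⁻¹, and c(product) read 87.2 mM by 2.1 h. At the start of the ash run, product formed at 504 mM h⁻¹, faster than that same loss of substrate, while partner fell to lost reagent at 564 mM h⁻¹, and by 15 h c(product) stood at 164 mM.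

The runs were generated by integration with made-up constants, and the scatter is random.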